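**Retrosynthetic overview**

1. Feature: ring A is a 1,4-disubstituted benzene (allyl at C4) held only through its C1–O bond to O3 on C3 of ring B, the catechol oxygen remote from the biaryl bond. Rings B and C, with the C5/C5' allyl groups and the C2/C2' hydroxyls, are magnolol, so ring A can be built on O3 instead of being coupled as an aryl group.
2. End game: the ring A allyl group comes from a benzylic bromide and a vinylstannane (Stille); the benzylic carbon comes from the methyl ester that the ring synthesis leaves para to oxygen; both MOM groups are removed last.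
3. Key disconnection: ring A comes from an aryl ethynyl ether (two ring carbons on O3) and methyl coumalate (four ring carbons and the ester) by [4+2] cycloaddition and loss of CO2.
4. The ynol ether comes from the C3 phenol and trichloroethylene (dichlorovinyl ether, then n-BuLi). The C3–OH comes from the C3–Br of monobrominated magnolol after MOM protection of O2 and O2', so O3 is the only free oxygen when it is vinylated.
5. Ring order: rings B and C are bought as magnolol; ring A is the only ring made, in step 6.

Key step: step 6

Assumption: the target has no stereocentre, no stereogenic double bond and a freely rotating biaryl axis, so only regiochemistry has to be controlled.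

**Route**

Step 1
Reactants: 1 magnolol (5,5'-diallylbiphenyl-2,2'-diol)
Product: 2 3-bromo-5,5'-diallylbiphenyl-2,2'-diol
Conditions: NBS (0.95 equiv), i-Pr2NH (10 mol%), CH2Cl2, −20 to 0 °C, dark
Reagents that add atoms: N-bromosuccinimide, O=C1CCC(=O)N1Br
Why: Amine-catalysed ortho-bromination of a phenol by NBS (electrophilic aromatic substitution) should outrun any reaction of NBS with the monosubstituted alkenes, C3 is the only activated open position of each ring because the para carbon carries the allyl group, and a slight deficit of NBS should stop this symmetric diol at the monobromide, which is separated from recovered 1 and the dibromide.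

Step 2
Reactants: 2 3-bromo-5,5'-diallylbiphenyl-2,2'-diol
Product: 3 3-bromo-5,5'-diallyl-2,2'-bis(methoxymethoxy)biphenyl
Conditions: NaH (2.5 equiv), MOMCl (2.5 equiv), THF–DMF, 0 °C to rt
Reagents that add atoms: chloromethyl methyl ether, COCCl
Why: Williamson-type O-alkylation of both sodium phenoxides with the very reactive α-chloro ether should mask O2 and O2' as MOM acetals that tolerate the organolithium, hydride and palladium steps and are removed together at the end.

Step 3
Reactants: 3 3-bromo-5,5'-diallyl-2,2'-bis(methoxymethoxy)biphenyl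
Product: 6 5,5'-diallyl-2,2'-bis(methoxymethoxy)biphenyl-3-ol, via aryllithium 4 (not isolated), via dimethyl arylboronate 5 (not isolated)
Conditions: n-BuLi (1.05 equiv), THF, −78 °C, 5 min; B(OMe)3, −78 °C to rt; then 30% H2O2, aq. NaOH, 0 °C to rt
Reagents that add atoms: hydrogen peroxide, OO
Why: Bromine–lithium exchange at −78 °C is faster than deprotonation of the ArCH2 allyl positions and gives an aryllithium stabilised by the neighbouring OMOM group, which is borylated and then oxidised by alkaline H2O2 (1,2-shift of aryl from boron to oxygen), a sequence that leaves unactivated alkenes and acetals untouched.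

Step 4
Reactants: 6 5,5'-diallyl-2,2'-bis(methoxymethoxy)biphenyl-3-ol; 7 trichloroethylene
Product: 9 5,5'-diallyl-3-{[(E)-1,2-dichlorovinyl]oxy}-2,2'-bis(methoxymethoxy)biphenyl, via dichloroacetylene 8 (not isolated)
Conditions: K2CO3 (2 equiv), trichloroethylene (2 equiv), DMF, 70 °C
Reagents that add atoms: none
Why: K2CO3 eliminates HCl from trichloroethylene to dichloroacetylene, to which the phenoxide adds in an anti sense before protonation (the known dichlorovinylation of phenols), giving the E ether at O3, the only free oxygen.

Step 5
Reactants: 9 5,5'-diallyl-3-{[(E)-1,2-dichlorovinyl]oxy}-2,2'-bis(methoxymethoxy)biphenyl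
Product: 12 5,5'-diallyl-3-(ethynyloxy)-2,2'-bis(methoxymethoxy)biphenyl, via chloroethynyl ether 10 (not isolated), via lithium aryloxyacetylide 11 (not isolated)
Conditions: n-BuLi (2.1 equiv), Et2O, −78 to −40 °C; H2O, −78 °C; cold work-up, taken at once into toluene for step 6
Reagents that add atoms: none
Why: n-BuLi removes the vinylic hydrogen and LiCl is lost to give the chloroalkyne, chlorine–lithium exchange with a second equivalent gives the lithium acetylide and water protonates it (the dichlorovinyl ether route to ynol ethers), all at temperatures where the allyl and MOM groups should not be metalated.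

Step 6
Reactants: 12 5,5'-diallyl-3-(ethynyloxy)-2,2'-bis(methoxymethoxy)biphenyl; 13 methyl coumalate
Product: 15 methyl 4-{[5,5'-diallyl-2,2'-bis(methoxymethoxy)biphenyl-3-yl]oxy}benzoate, via bicyclic lactone 14 (not isolated)
Conditions: methyl coumalate (3 equiv), BHT (cat.), toluene, argon, 60 to 90 °C, held at the lowest temperature at which CO2 is evolved
Reagents that add atoms: none
Why: The electron-poor 2-pyrone acts as the diene and the electron-rich ynol ether as the dienophile in an inverse-electron-demand Diels–Alder reaction: an asynchronous concerted [4+2] addition across C3 and C6 of the pyrone gives the bridged lactone 14, which loses CO2 by retro-[4+2] at the same temperature and so delivers the benzene without an oxidation step. The closest known reaction type is the cycloaddition of methyl coumalate and related 2-pyrones with ynamines, ketene acetals and enol ethers followed by CO2 extrusion. Ring A is closed by this intermolecular [4+2] annulation, four ring carbons (C3 to C6) coming from the pyrone and two from the alkyne, with both new C–C bonds formed in the cycloaddition. The two bridgehead stereocentres of racemic 14 are erased on aromatisation, so no stereocentre has to be controlled. The step needs para regiochemistry, which the polarisation of the partners secures: the nucleophilic terminal alkyne carbon bonds to C6 of the coumalate (β to the ester, δ to the lactone carbonyl), so the oxygen-bearing carbon bonds to C3 and ends para to CO2Me. It also needs chemoselectivity for the ynol ether over the two allyl groups, which holds because unactivated terminal alkenes add to methyl coumalate only at much higher temperature, while excess pyrone and the mildest workable temperature should keep capture ahead of decay of the labile aryl ethynyl ether.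

Step 7
Reactants: 15 methyl 4-{[5,5'-diallyl-2,2'-bis(methoxymethoxy)biphenyl-3-yl]oxy}benzoate
Product: 16 (4-{[5,5'-diallyl-2,2'-bis(methoxymethoxy)biphenyl-3-yl]oxy}phenyl)methanol
Conditions: i-Bu2AlH (2.5 equiv), CH2Cl2, −78 to 0 °C; aq. potassium sodium tartrate work-up
Reagents that add atoms: none
Why: i-Bu2AlH reduces the aryl ester through the aldehyde to the benzylic alcohol (hydride reduction) without touching alkenes, MOM acetals or the diaryl ether.

Step 8
Reactants: 16 (4-{[5,5'-diallyl-2,2'-bis(methoxymethoxy)biphenyl-3-yl]oxy}phenyl)methanol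
Product: 17 5,5'-diallyl-3-[4-(bromomethyl)phenoxy]-2,2'-bis(methoxymethoxy)biphenyl
Conditions: CBr4, PPh3, CH2Cl2, 0 °C
Reagents that add atoms: carbon tetrabromide, BrC(Br)(Br)Br
Why: Appel reaction, in which the alcohol is activated as an alkoxyphosphonium ion and displaced by bromide (SN2) under near-neutral conditions that the MOM ethers and alkenes should tolerate.

Step 9
Reactants: 17 5,5'-diallyl-3-[4-(bromomethyl)phenoxy]-2,2'-bis(methoxymethoxy)biphenyl; 18 tributyl(vinyl)stannane
Product: 19 5,5'-diallyl-3-(4-allylphenoxy)-2,2'-bis(methoxymethoxy)biphenyl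
Conditions: Pd(PPh3)4 (5 mol%), degassed toluene, 80 °C
Reagents that add atoms: none
Why: Stille coupling, in which zerovalent palladium inserts into the benzylic C–Br bond, the vinyl group is transferred from tin and reductive elimination forms the ArCH2–CH=CH2 bond, the benzylpalladium intermediate having no β-hydrogen to eliminate and the neutral conditions leaving the other two allyl groups unisomerised.

Step 10
Reactants: 19 5,5'-diallyl-3-(4-allylphenoxy)-2,2'-bis(methoxymethoxy)biphenyl
Product: 20 isodunnianol (5,5'-diallyl-3-(4-allylphenoxy)biphenyl-2,2'-diol)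
Conditions: HCl (3 M aq.), MeOH–THF, 45 °C
Reagents that add atoms: none
Why: Acid-catalysed methanolysis of the two MOM acetals (transacetalisation to dimethoxymethane) frees both phenols under conditions too mild to hydrate or shift the allyl double bonds or cleave the diaryl ether.

**Compound list**

1 | magnolol (5,5'-diallylbiphenyl-2,2'-diol) | C=CCc1ccc(O)c(-c2cc(CC=C)ccc2O)c1 | starting material
2 | 3-bromo-5,5'-diallylbiphenyl-2,2'-diol | C=CCc1ccc(O)c(-c2cc(CC=C)cc(Br)c2O)c1 | intermediate
3 | 3-bromo-5,5'-diallyl-2,2'-bis(methoxymethoxy)biphenyl | C=CCc1ccc(OCOC)c(-c2cc(CC=C)cc(Br)c2OCOC)c1 | intermediate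
4 | [5,5'-diallyl-2,2'-bis(methoxymethoxy)biphenyl-3-yl]lithium (formed in the flask) | [Li]c1cc(CC=C)cc(-c2cc(CC=C)ccc2OCOC)c1OCOC | intermediate
5 | dimethyl [5,5'-diallyl-2,2'-bis(methoxymethoxy)biphenyl-3-yl]boronate (formed in the flask) | COB(OC)c1cc(CC=C)cc(-c2cc(CC=C)ccc2OCOC)c1OCOC | intermediate
6 | 5,5'-diallyl-2,2'-bis(methoxymethoxy)biphenyl-3-ol | Oc1cc(CC=C)cc(-c2cc(CC=C)ccc2OCOC)c1OCOC | intermediate
7 | trichloroethylene | ClC=C(Cl)Cl | starting material
8 | dichloroacetylene (formed in the flask) | ClC#CCl | intermediate
9 | 5,5'-diallyl-3-{[(E)-1,2-dichlorovinyl]oxy}-2,2'-bis(methoxymethoxy)biphenyl | Cl/C=C(/Cl)Oc1cc(CC=C)cc(-c2cc(CC=C)ccc2OCOC)c1OCOC | intermediate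
10 | 5,5'-diallyl-3-[(chloroethynyl)oxy]-2,2'-bis(methoxymethoxy)biphenyl (formed in the flask) | ClC#COc1cc(CC=C)cc(-c2cc(CC=C)ccc2OCOC)c1OCOC | intermediate
11 | lithium 2-{[5,5'-diallyl-2,2'-bis(methoxymethoxy)biphenyl-3-yl]oxy}ethynide (formed in the flask) | [Li]C#COc1cc(CC=C)cc(-c2cc(CC=C)ccc2OCOC)c1OCOC | intermediate
12 | 5,5'-diallyl-3-(ethynyloxy)-2,2'-bis(methoxymethoxy)biphenyl | C#COc1cc(CC=C)cc(-c2cc(CC=C)ccc2OCOC)c1OCOC | intermediate
13 | methyl coumalate (methyl 2-oxo-2H-pyran-5-carboxylate) | COC(=O)C1=COC(=O)C=C1 | starting material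
14 | methyl 5-{[5,5'-diallyl-2,2'-bis(methoxymethoxy)biphenyl-3-yl]oxy}-3-oxo-2-oxabicyclo[2.2.2]octa-5,7-diene-7-carboxylate (racemic, one enantiomer drawn; formed in the flask) | O=C1O[C@@H]2C=C(Oc3cc(CC=C)cc(-c4cc(CC=C)ccc4OCOC)c3OCOC)[C@H]1C=C2C(=O)OC | intermediate
15 | methyl 4-{[5,5'-diallyl-2,2'-bis(methoxymethoxy)biphenyl-3-yl]oxy}benzoate | COC(=O)c1ccc(Oc2cc(CC=C)cc(-c3cc(CC=C)ccc3OCOC)c2OCOC)cc1 | intermediate
16 | (4-{[5,5'-diallyl-2,2'-bis(methoxymethoxy)biphenyl-3-yl]oxy}phenyl)methanol | OCc1ccc(Oc2cc(CC=C)cc(-c3cc(CC=C)ccc3OCOC)c2OCOC)cc1 | intermediate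
17 | 5,5'-diallyl-3-[4-(bromomethyl)phenoxy]-2,2'-bis(methoxymethoxy)biphenyl | BrCc1ccc(Oc2cc(CC=C)cc(-c3cc(CC=C)ccc3OCOC)c2OCOC)cc1 | intermediate
18 | tributyl(vinyl)stannane | C=C[Sn](CCCC)(CCCC)CCCC | starting material
19 | 5,5'-diallyl-3-(4-allylphenoxy)-2,2'-bis(methoxymethoxy)biphenyl | C=CCc1ccc(Oc2cc(CC=C)cc(-c3cc(CC=C)ccc3OCOC)c2OCOC)cc1 | intermediate
20 | isodunnianol | C=CCc1ccc(Oc2cc(CC=C)cc(-c3cc(CC=C)ccc3O)c2O)cc1 | target

**Step count and risks**

Total step count: 10. Longest linear sequence: 10 steps, from magnolol 1 to isodunnianol 20; compounds 7, 13 and 18 are bought.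

Steps most likely to fail:

Step 6. The aryl ethynyl ether may oligomerise or add adventitious water faster than the pyrone captures it, or regiocontrol may be incomplete, so that little para-benzoate is formed. The fallback gives up building ring A and attaches it instead. It sets out from phenol 6, which should undergo nucleophilic aromatic substitution with 4-fluorobenzaldehyde (K2CO3, DMF, 90 °C) to give 4-{[5,5'-diallyl-2,2'-bis(methoxymethoxy)biphenyl-3-yl]oxy}benzaldehyde F1. Reduction with NaBH4 in MeOH at 0 °C should then give benzylic alcohol 16, where the route is rejoined for steps 8 to 10.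

Step 5. The terminal ynol ether may be lost during aqueous work-up and concentration (oligomerisation, hydration), and some lithiation at the ArCH2 positions may erode the material. The fallback masks the alkyne carbon. It sets out from dichlorovinyl ether 9 and, after the same treatment with n-BuLi, quenches acetylide 11 with Me3SiCl instead of water. This should give ({[5,5'-diallyl-2,2'-bis(methoxymethoxy)biphenyl-3-yl]oxy}ethynyl)trimethylsilane F2, a C-silyl ynol ether that should survive chromatography and storage. Desilylation with Bu4NF in THF at −40 °C just before the cycloaddition should release ynol ether 12, where the route is rejoined, so the labile compound is never concentrated or stored.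

Step 1. Over-bromination to the 3,3'-dibromide and electrophilic attack of bromine on the allyl double bonds may leave little monobromide. The fallback introduces O3 through a formyl group instead of bromine and sets out from magnolol 1:
- Monoprotection (NaH 1 equiv, MOMCl, THF, 0 °C) should give 5,5'-diallyl-2'-(methoxymethoxy)biphenyl-2-ol F3.
- Magnesium-mediated ortho-formylation of the remaining phenol (MgCl2, Et3N, paraformaldehyde, MeCN, reflux) should give 5,5'-diallyl-2-hydroxy-2'-(methoxymethoxy)biphenyl-3-carbaldehyde F4.
- Protection (MOMCl, i-Pr2NEt, CH2Cl2) should give 5,5'-diallyl-2,2'-bis(methoxymethoxy)biphenyl-3-carbaldehyde F5.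
- Baeyer–Villiger oxidation of the electron-rich aldehyde (mCPBA, NaHCO3, CH2Cl2, 0 °C), which should be faster than epoxidation of monosubstituted alkenes, should give 5,5'-diallyl-2,2'-bis(methoxymethoxy)biphenyl-3-yl formate F6.
- Methanolysis (K2CO3, MeOH) should give phenol 6, where the route is rejoined at step 4.

**Further compounds**

F1 | step 6 | 4-{[5,5'-diallyl-2,2'-bis(methoxymethoxy)biphenyl-3-yl]oxy}benzaldehyde | O=Cc1ccc(Oc2cc(CC=C)cc(-c3cc(CC=C)ccc3OCOC)c2OCOC)cc1
F2 | step 5 | ({[5,5'-diallyl-2,2'-bis(methoxymethoxy)biphenyl-3-yl]oxy}ethynyl)trimethylsilane | C[Si](C)(C)C#COc1cc(CC=C)cc(-c2cc(CC=C)ccc2OCOC)c1OCOC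
F3 | step 1 | 5,5'-diallyl-2'-(methoxymethoxy)biphenyl-2-ol | C=CCc1ccc(OCOC)c(-c2cc(CC=C)ccc2O)c1
F4 | step 1 | 5,5'-diallyl-2-hydroxy-2'-(methoxymethoxy)biphenyl-3-carbaldehyde | O=Cc1cc(CC=C)cc(-c2cc(CC=C)ccc2OCOC)c1O
F5 | step 1 | 5,5'-diallyl-2,2'-bis(methoxymethoxy)biphenyl-3-carbaldehyde | O=Cc1cc(CC=C)cc(-c2cc(CC=C)ccc2OCOC)c1OCOC
F6 | step 1 | 5,5'-diallyl-2,2'-bis(methoxymethoxy)biphenyl-3-yl formate | O=COc1cc(CC=C)cc(-c2cc(CC=C)ccc2OCOC)c1OCOC
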